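Numbering: ring A carbocycle C1 (CMe2), C2 (CHBr), C3, C4, C5 (C–Me, O6), C11 (fusion CH); ring B oxepane O6, C7 (=C12HBr), C8–C9 epoxide, C10. The route rests on disconnecting C1–C2: because quaternary C1 lies between C2 and C11, it can be the γ-terminus of an allylsilane attacking a C2 aldehyde. One Lewis-acid step closes ring A, builds C1, places oxygen at C2 for the later bromide and leaves exocyclic C11=C10 for growing ring B. The precursor is an (R)-linalool-derived aldehyde whose C5 (methyl, silyloxy O6) bears the tetrasubstituted allylsilane C11(CH2SiMe3)=C1Me2.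

Key step: step 9

Remark: 13 is drawn as the C2 epimer expected from step 9; should the other epimer also form, both converge at ketone 17, since C2 is not stereogenic from step 11 until step 18.

Step 1
Reactants: 1 (R)-linalool
Product: 2 (3R)-3-[(tert-butyldimethylsilyl)oxy]-3,7-dimethylocta-1,6-diene
Conditions: TBSOTf, 2,6-lutidine, CH2Cl2, 0 °C → rt
Reagents that add atoms: tert-butyldimethylsilyl trifluoromethanesulfonate, CC(C)(C)[Si](C)(C)OS(=O)(=O)C(F)(F)F
Why: Silyl triflate with a hindered pyridine base silylates tertiary allylic alcohols readily (O-silylation), and the bulky silyl group is chosen because it should survive the acetal steps, the potassium enolate of step 6 without O-to-O silyl shift and TiCl4 at low temperature; the linalool carbinol centre (later C5) is untouched.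

Step 2
Reactants: 2 (3R)-3-[(tert-butyldimethylsilyl)oxy]-3,7-dimethylocta-1,6-diene
Product: 4 (3R)-3-[(tert-butyldimethylsilyl)oxy]-6,6-dimethoxy-3-methylhex-1-ene, via aldehyde 3 (not isolated)
Conditions: O3, CH2Cl2, −78 °C (Sudan Red 7B end point); Me2S, −78 °C → rt; then HC(OMe)3, MeOH, PPTS, rt
Reagents that add atoms: trimethyl orthoformate, COC(OC)OC; ozone, [O-][O+]=O (oxygen of intermediate 3 only)
Why: Ozonolysis is chemoselective for the electron-rich trisubstituted alkene over the vinyl group, which is deactivated by the adjacent silyloxy carbon, and the crude aldehyde is masked in the same flask as its dimethyl acetal (acid-catalysed acetalisation) so that it survives the organometallic steps.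

Step 3
Reactants: 4 (3R)-3-[(tert-butyldimethylsilyl)oxy]-6,6-dimethoxy-3-methylhex-1-ene
Product: 5 (2R)-2-[(tert-butyldimethylsilyl)oxy]-5,5-dimethoxy-2-methylpentanal
Conditions: O3, CH2Cl2, −78 °C; Me2S, −78 °C → rt
Reagents that add atoms: ozone, [O-][O+]=O
Why: A second ozonolysis cleaves the remaining vinyl group to the α-quaternary aldehyde, which cannot epimerise, while the acyclic acetal and the silyl ether are inert at −78 °C.

Step 4
Reactants: 5 (2R)-2-[(tert-butyldimethylsilyl)oxy]-5,5-dimethoxy-2-methylpentanal; 6 isopropylmagnesium bromide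
Product: 7 (4R)-4-[(tert-butyldimethylsilyl)oxy]-7,7-dimethoxy-2,4-dimethylheptan-3-ol (both C3 epimers)
Conditions: i-PrMgBr, CeCl3, THF, −78 → 0 °C; cold aq. NH4Cl
Reagents that add atoms: none
Why: Grignard addition to the hindered aldehyde, with CeCl3 to suppress β-hydride reduction by the branched reagent and a cold quench to prevent silyl migration, should give the carbinol, whose configuration is irrelevant because it is oxidised in step 5.

Step 5
Reactants: 7 (4R)-4-[(tert-butyldimethylsilyl)oxy]-7,7-dimethoxy-2,4-dimethylheptan-3-ol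
Product: 8 (4R)-4-[(tert-butyldimethylsilyl)oxy]-7,7-dimethoxy-2,4-dimethylheptan-3-one
Conditions: Dess–Martin periodinane, NaHCO3, CH2Cl2, rt
Reagents that add atoms: none
Why: Dess–Martin oxidation under bicarbonate buffer converts the hindered secondary alcohol into the isopropyl ketone without touching the acid-labile acetal.

Step 6
Reactants: 8 (4R)-4-[(tert-butyldimethylsilyl)oxy]-7,7-dimethoxy-2,4-dimethylheptan-3-one
Product: 9 (4R)-4-[(tert-butyldimethylsilyl)oxy]-7,7-dimethoxy-2,4-dimethylhept-2-en-3-yl trifluoromethanesulfonate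
Conditions: KN(SiMe3)2, THF, −78 °C; PhNTf2, −78 → 0 °C
Reagents that add atoms: N-phenylbis(trifluoromethanesulfonimide), O=S(=O)(N(c1ccccc1)S(=O)(=O)C(F)(F)F)C(F)(F)F
Why: The ketone has a single enolisable position, the isopropyl methine, so deprotonation and O-triflation (enol triflate formation) can only give the tetrasubstituted enol triflate that fixes the future C11=C1 alkene.

Step 7
Reactants: 9 (4R)-4-[(tert-butyldimethylsilyl)oxy]-7,7-dimethoxy-2,4-dimethylhept-2-en-3-yl trifluoromethanesulfonate; 10 (trimethylsilyl)methylmagnesium chloride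
Product: 11 (4R)-4-[(tert-butyldimethylsilyl)oxy]-7,7-dimethoxy-2,4-dimethyl-3-[(trimethylsilyl)methyl]hept-2-ene
Conditions: Me3SiCH2MgCl, Pd(PPh3)4 (5 mol %), THF, rt → 50 °C
Reagents that add atoms: none
Why: Kumada–Corriu coupling of enol triflates with Me3SiCH2MgCl under Pd(PPh3)4 catalysis is a standard allylsilane synthesis and places C10 with its silicon on C11.

Step 8
Reactants: 11 (4R)-4-[(tert-butyldimethylsilyl)oxy]-7,7-dimethoxy-2,4-dimethyl-3-[(trimethylsilyl)methyl]hept-2-ene
Product: 12 (4R)-4-[(tert-butyldimethylsilyl)oxy]-4,6-dimethyl-5-[(trimethylsilyl)methyl]hept-5-enal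
Conditions: PPTS, acetone/H2O, 40 °C
Reagents that add atoms: water, O
Why: Mild acid-catalysed acetal hydrolysis with pyridinium tosylate in wet acetone should free the aldehyde without protodesilylating the allylsilane or cleaving the tertiary silyl ether.

Step 9
Reactants: 12 (4R)-4-[(tert-butyldimethylsilyl)oxy]-4,6-dimethyl-5-[(trimethylsilyl)methyl]hept-5-enal
Product: 13 (1R,4R)-4-[(tert-butyldimethylsilyl)oxy]-2,2,4-trimethyl-3-methylidenecyclohexan-1-ol
Conditions: TiCl4, CH2Cl2, −78 °C; aq. NaHCO3
Reagents that add atoms: none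
Why: TiCl4 activates the C2 aldehyde, the tetrasubstituted allylsilane attacks it through its dimethyl-bearing γ-carbon C1 (anti SE2′) to form the C1–C2 bond, and the β-silyl cation at C11 collapses by loss of the trimethylsilyl group to the exocyclic C11=C10 alkene. The closest known reaction type is the intramolecular Hosomi–Sakurai addition of γ,γ-disubstituted allylsilanes to aldehydes, an established way to make a quaternary carbon next to a new carbinol. Ring A closes in a 6-exo-trig mode with respect to the carbonyl group (both alkene carbons, C1 and C11, become ring members) through a chair-like transition state. The new C2 stereocentre is controlled by that chair and by the linalool-derived C5 centre: the C5 oxygen rather than the C5 methyl group takes the position on the face of the departing silicon, and the titanium-bound oxygen lies synclinal to the alkene, away from both C1 methyl groups, which should place the hydroxyl trans to the C5 oxygen (this centre is erased in step 11). The selectivity needed is bonding through C1 and not C10, secured because only attack at C1 develops a cation at C11 that the C–Si bond stabilises, together with survival of the tertiary allylic silyl ether, secured by the bulky silyl group and the low temperature.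

Step 10
Reactants: 13 (1R,4R)-4-[(tert-butyldimethylsilyl)oxy]-2,2,4-trimethyl-3-methylidenecyclohexan-1-ol; 14 vinyl bromide
Product: 16 (1R,3R,4R)-4-[(tert-butyldimethylsilyl)oxy]-2,2,4-trimethyl-3-(prop-2-en-1-yl)cyclohexan-1-ol, via alkylborane 15 (not isolated)
Conditions: 9-BBN (2.5 equiv), THF, rt → 60 °C; then vinyl bromide, PdCl2(dppf) (5 mol %), 3 M aq. NaOH, THF, rt → 50 °C
Reagents that add atoms: none
Why: Hydroboration puts boron on terminal C10 and should deliver hydrogen to C11 from the face anti to the C5 methyl group and the axial C1 methyl group, in the chair that keeps the C5 silyloxy group in the alkene plane (substrate control, as for other 2-methylenecycloalkyl silyl ethers with 9-BBN), which sets C11 with C10 trans to O6; the B-alkyl borane then undergoes Suzuki–Miyaura coupling with vinyl bromide to add C9.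

Step 11
Reactants: 16 (1R,3R,4R)-4-[(tert-butyldimethylsilyl)oxy]-2,2,4-trimethyl-3-(prop-2-en-1-yl)cyclohexan-1-ol
Product: 17 (3R,4R)-4-[(tert-butyldimethylsilyl)oxy]-2,2,4-trimethyl-3-(prop-2-en-1-yl)cyclohexan-1-one
Conditions: Dess–Martin periodinane, NaHCO3, CH2Cl2, rt
Reagents that add atoms: none
Why: Dess–Martin oxidation of the neopentyl secondary alcohol gives the ketone and removes the C2 stereocentre, so both carbinol epimers would converge here.

Step 12
Reactants: 17 (3R,4R)-4-[(tert-butyldimethylsilyl)oxy]-2,2,4-trimethyl-3-(prop-2-en-1-yl)cyclohexan-1-one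
Product: 18 (4R,5R)-4-[(tert-butyldimethylsilyl)oxy]-4,6,6-trimethyl-5-(prop-2-en-1-yl)cyclohex-1-en-1-yl trifluoromethanesulfonate
Conditions: KN(SiMe3)2, THF, −78 °C; PhNTf2, −78 → 0 °C
Reagents that add atoms: N-phenylbis(trifluoromethanesulfonimide), O=S(=O)(N(c1ccccc1)S(=O)(=O)C(F)(F)F)C(F)(F)F
Why: C1 is quaternary, so the ketone can enolise only toward C3 and O-triflation of the potassium enolate (enol triflate formation) gives one regioisomer.

Step 13
Reactants: 18 (4R,5R)-4-[(tert-butyldimethylsilyl)oxy]-4,6,6-trimethyl-5-(prop-2-en-1-yl)cyclohex-1-en-1-yl trifluoromethanesulfonate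
Product: 19 tert-butyl{[(1R,6R)-4-bromo-1,5,5-trimethyl-6-(prop-2-en-1-yl)cyclohex-3-en-1-yl]oxy}dimethylsilane
Conditions: Ni(cod)2 (10 mol %), LiBr, DMA/THF, rt
Reagents that add atoms: lithium bromide, [Li+].[Br-]
Why: Nickel-catalysed triflate-to-halide exchange of enol triflates (oxidative addition, anion exchange, C–Br reductive elimination) should give the alkenyl bromide under neutral conditions at room temperature, leaving the allyl group and the silyl ether intact.

Step 14
Reactants: 19 tert-butyl{[(1R,6R)-4-bromo-1,5,5-trimethyl-6-(prop-2-en-1-yl)cyclohex-3-en-1-yl]oxy}dimethylsilane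
Product: 20 (1R,6R)-4-bromo-1,5,5-trimethyl-6-(prop-2-en-1-yl)cyclohex-3-en-1-ol
Conditions: Bu4NF, THF, 60 °C
Reagents that add atoms: none
Why: Fluoride-mediated desilylation, run warm because the tertiary silyl ether is hindered, frees the C5 hydroxyl (O6) with no other fluoride-sensitive group present.

Step 15
Reactants: 20 (1R,6R)-4-bromo-1,5,5-trimethyl-6-(prop-2-en-1-yl)cyclohex-3-en-1-ol; 21 methacryloyl chloride
Product: 22 (1R,6R)-4-bromo-1,5,5-trimethyl-6-(prop-2-en-1-yl)cyclohex-3-en-1-yl 2-methylprop-2-enoate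
Conditions: KN(SiMe3)2, THF, −78 °C; methacryloyl chloride, −78 → 0 °C
Reagents that add atoms: none
Why: O-Acylation of the tertiary potassium alkoxide with the acid chloride (esterification) attaches C7 and C8 with its methyl group to O6, and the non-nucleophilic amide base leaves the alkenyl bromide alone.

Step 16
Reactants: 22 (1R,6R)-4-bromo-1,5,5-trimethyl-6-(prop-2-en-1-yl)cyclohex-3-en-1-yl 2-methylprop-2-enoate
Product: 23 (5aR,9aR)-7-bromo-3,6,6,9a-tetramethyl-5a,6,9,9a-tetrahydro-1-benzoxepin-2(5H)-one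
Conditions: second-generation Hoveyda–Grubbs catalyst (5 mol %), toluene (dilute), 80 °C
Reagents that add atoms: none
Why: Ring-closing metathesis starts at the terminal allyl alkene and closes onto the methacrylate to give the trisubstituted C8=C9 bond of the seven-membered lactone (ring B, trans-fused because O6 and C10 are both equatorial), while the hindered ring bromoalkene does not engage the ruthenium carbene.

Step 17
Reactants: 23 (5aR,9aR)-7-bromo-3,6,6,9a-tetramethyl-5a,6,9,9a-tetrahydro-1-benzoxepin-2(5H)-one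
Product: 24 (3S,4S,5aR,9aR)-7-bromo-3,4-epoxy-3,6,6,9a-tetramethyl-4,5,5a,6,9,9a-hexahydro-1-benzoxepin-2(3H)-one
Conditions: t-BuOOH, n-BuLi, THF, −78 °C; then 23, −20 °C → rt
Reagents that add atoms: tert-butyl hydroperoxide, CC(C)(C)OO
Why: In this Weitz–Scheffer epoxidation the peroxide anion adds conjugately to C9 and the lactone enolate closes the oxirane, which spares the bromoalkene because it is not a Michael acceptor, and attack should come from the face of the C11 hydrogen, away from the axial methyl groups on C5 and C1 that cover the other face of ring B, setting C8 and C9 together.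

Step 18
Reactants: 24 (3S,4S,5aR,9aR)-7-bromo-3,4-epoxy-3,6,6,9a-tetramethyl-4,5,5a,6,9,9a-hexahydro-1-benzoxepin-2(3H)-one
Product: 25 (3S,4S,5aR,7R,9aR)-7-bromo-3,4-epoxy-3,6,6,9a-tetramethyloctahydro-1-benzoxepin-2(3H)-one
Conditions: Mn(dpm)3 (10 mol %; dpm = 2,2,6,6-tetramethylheptane-3,5-dionate), PhSiH3, t-BuOOH, i-PrOH, rt
Reagents that add atoms: none
Why: Metal-hydride hydrogen-atom-transfer hydrogenation (Mukaiyama-type), a method known to reduce alkenyl halides to alkyl halides without C–Br cleavage, adds a hydrogen atom to C3 and then quenches the α-bromo C2 radical along the axial trajectory, anti to the axial C1 methyl group of the now rigid trans-fused chair, so that bromine ends up equatorial.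

Step 19
Reactants: 25 (3S,4S,5aR,7R,9aR)-7-bromo-3,4-epoxy-3,6,6,9a-tetramethyloctahydro-1-benzoxepin-2(3H)-one
Product: 26 (3S,4S,5aR,7R,9aR)-7-bromo-2-(dibromomethylidene)-3,4-epoxy-3,6,6,9a-tetramethyldecahydro-1-benzoxepine
Conditions: [Ph3PCHBr2]Br, KOt-Bu, toluene/THF, 0 °C → rt; then 25, rt → 70 °C
Reagents that add atoms: (dibromomethyl)triphenylphosphonium bromide, BrC(Br)[P+](c1ccccc1)(c1ccccc1)c1ccccc1.[Br-]
Why: Wittig-type dibromomethylenation of a lactone carbonyl by Ph3P=CBr2 (Ramirez olefination) is known for α-oxygenated lactones, the class to which this epoxy lactone belongs, and generating the ylide from the phosphonium salt avoids the Ph3PBr2 that could open the epoxide.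

Step 20
Reactants: 26 (3S,4S,5aR,7R,9aR)-7-bromo-2-(dibromomethylidene)-3,4-epoxy-3,6,6,9a-tetramethyldecahydro-1-benzoxepine
Product: 27 (2E,3S,4S,5aR,7R,9aR)-7-bromo-2-(bromomethylidene)-3,4-epoxy-3,6,6,9a-tetramethyldecahydro-1-benzoxepine (CNP0375295.2)
Conditions: Bu3SnH (1.1 equiv), Pd(PPh3)4 (5 mol %), toluene, rt
Reagents that add atoms: none
Why: Palladium-catalysed hydrogenolysis of 1,1-dibromoalkenes with Bu3SnH is stereoselective because zerovalent palladium inserts into the less hindered C–Br bond, here the one cis to O6 and remote from quaternary C8, so hydride replaces that bromine and the remaining bromine is cis to C8, which is the required E enol ether; the neopentyl alkyl bromide and the epoxide should not react at room temperature.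

Compound list
1 | (R)-linalool | C=C[C@](C)(O)CCC=C(C)C | starting material
2 | (3R)-3-[(tert-butyldimethylsilyl)oxy]-3,7-dimethylocta-1,6-diene | C=C[C@](C)(O[Si](C)(C)C(C)(C)C)CCC=C(C)C | intermediate
3 | (4R)-4-[(tert-butyldimethylsilyl)oxy]-4-methylhex-5-enal | C=C[C@](C)(O[Si](C)(C)C(C)(C)C)CCC=O | intermediate
4 | (3R)-3-[(tert-butyldimethylsilyl)oxy]-6,6-dimethoxy-3-methylhex-1-ene | C=C[C@](C)(O[Si](C)(C)C(C)(C)C)CCC(OC)OC | intermediate
5 | (2R)-2-[(tert-butyldimethylsilyl)oxy]-5,5-dimethoxy-2-methylpentanal | O=C[C@](C)(O[Si](C)(C)C(C)(C)C)CCC(OC)OC | intermediate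
6 | isopropylmagnesium bromide | CC(C)[Mg]Br | starting material
7 | (4R)-4-[(tert-butyldimethylsilyl)oxy]-7,7-dimethoxy-2,4-dimethylheptan-3-ol (C3 epimers) | CC(C)C(O)[C@](C)(O[Si](C)(C)C(C)(C)C)CCC(OC)OC | intermediate
8 | (4R)-4-[(tert-butyldimethylsilyl)oxy]-7,7-dimethoxy-2,4-dimethylheptan-3-one | CC(C)C(=O)[C@](C)(O[Si](C)(C)C(C)(C)C)CCC(OC)OC | intermediate
9 | (4R)-4-[(tert-butyldimethylsilyl)oxy]-7,7-dimethoxy-2,4-dimethylhept-2-en-3-yl trifluoromethanesulfonate | CC(C)=C(OS(=O)(=O)C(F)(F)F)[C@](C)(O[Si](C)(C)C(C)(C)C)CCC(OC)OC | intermediate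
10 | (trimethylsilyl)methylmagnesium chloride | C[Si](C)(C)C[Mg]Cl | starting material
11 | (4R)-4-[(tert-butyldimethylsilyl)oxy]-7,7-dimethoxy-2,4-dimethyl-3-[(trimethylsilyl)methyl]hept-2-ene | CC(C)=C(C[Si](C)(C)C)[C@](C)(O[Si](C)(C)C(C)(C)C)CCC(OC)OC | intermediate
12 | (4R)-4-[(tert-butyldimethylsilyl)oxy]-4,6-dimethyl-5-[(trimethylsilyl)methyl]hept-5-enal | O=CCC[C@@](C)(O[Si](C)(C)C(C)(C)C)C(C[Si](C)(C)C)=C(C)C | intermediate
13 | (1R,4R)-4-[(tert-butyldimethylsilyl)oxy]-2,2,4-trimethyl-3-methylidenecyclohexan-1-ol | CC1(C)[C@H](O)CC[C@@](C)(O[Si](C)(C)C(C)(C)C)C1=C | intermediate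
14 | vinyl bromide | C=CBr | starting material
15 | B-alkyl-9-BBN adduct of 13 (boron on C10, hydrogen on C11 cis to O6, C2 oxygen as its O-9-BBN borinate) | CC1(C)[C@H](OB2C3CCCC2CCC3)CC[C@@](C)(O[Si](C)(C)C(C)(C)C)[C@@H]1CB1C2CCCC1CCC2 | intermediate
16 | (1R,3R,4R)-4-[(tert-butyldimethylsilyl)oxy]-2,2,4-trimethyl-3-(prop-2-en-1-yl)cyclohexan-1-ol | CC1(C)[C@H](O)CC[C@@](C)(O[Si](C)(C)C(C)(C)C)[C@@H]1CC=C | intermediate
17 | (3R,4R)-4-[(tert-butyldimethylsilyl)oxy]-2,2,4-trimethyl-3-(prop-2-en-1-yl)cyclohexan-1-one | CC1(C)C(=O)CC[C@@](C)(O[Si](C)(C)C(C)(C)C)[C@@H]1CC=C | intermediate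
18 | (4R,5R)-4-[(tert-butyldimethylsilyl)oxy]-4,6,6-trimethyl-5-(prop-2-en-1-yl)cyclohex-1-en-1-yl trifluoromethanesulfonate | CC1(C)C(OS(=O)(=O)C(F)(F)F)=CC[C@@](C)(O[Si](C)(C)C(C)(C)C)[C@@H]1CC=C | intermediate
19 | tert-butyl{[(1R,6R)-4-bromo-1,5,5-trimethyl-6-(prop-2-en-1-yl)cyclohex-3-en-1-yl]oxy}dimethylsilane | CC1(C)C(Br)=CC[C@@](C)(O[Si](C)(C)C(C)(C)C)[C@@H]1CC=C | intermediate
20 | (1R,6R)-4-bromo-1,5,5-trimethyl-6-(prop-2-en-1-yl)cyclohex-3-en-1-ol | CC1(C)C(Br)=CC[C@@](C)(O)[C@@H]1CC=C | intermediate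
21 | methacryloyl chloride | C=C(C)C(=O)Cl | starting material
22 | (1R,6R)-4-bromo-1,5,5-trimethyl-6-(prop-2-en-1-yl)cyclohex-3-en-1-yl 2-methylprop-2-enoate | CC1(C)C(Br)=CC[C@@](C)(OC(=O)C(C)=C)[C@@H]1CC=C | intermediate
23 | (5aR,9aR)-7-bromo-3,6,6,9a-tetramethyl-5a,6,9,9a-tetrahydro-1-benzoxepin-2(5H)-one | CC1(C)C(Br)=CC[C@@]2(C)OC(=O)C(C)=CC[C@H]12 | intermediate
24 | (3S,4S,5aR,9aR)-7-bromo-3,4-epoxy-3,6,6,9a-tetramethyl-4,5,5a,6,9,9a-hexahydro-1-benzoxepin-2(3H)-one (epoxide oxygen on the face of the ring-fusion hydrogen) | CC1(C)C(Br)=CC[C@@]2(C)OC(=O)[C@@]3(C)O[C@H]3C[C@H]12 | intermediate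
25 | (3S,4S,5aR,7R,9aR)-7-bromo-3,4-epoxy-3,6,6,9a-tetramethyloctahydro-1-benzoxepin-2(3H)-one (equatorial bromine) | CC1(C)[C@H](Br)CC[C@@]2(C)OC(=O)[C@@]3(C)O[C@H]3C[C@H]12 | intermediate
26 | (3S,4S,5aR,7R,9aR)-7-bromo-2-(dibromomethylidene)-3,4-epoxy-3,6,6,9a-tetramethyldecahydro-1-benzoxepine | CC1(C)[C@H](Br)CC[C@@]2(C)OC(=C(Br)Br)[C@@]3(C)O[C@H]3C[C@H]12 | intermediate
27 | (2E,3S,4S,5aR,7R,9aR)-7-bromo-2-(bromomethylidene)-3,4-epoxy-3,6,6,9a-tetramethyldecahydro-1-benzoxepine (CNP0375295.2) | CC1(C)[C@H](Br)CC[C@@]2(C)O/C(=C/Br)[C@@]3(C)O[C@H]3C[C@H]12 | target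

Total step count: 20. Longest linear sequence: 20 steps from (R)-linalool (1).

Steps most likely to fail

Step 9. The Lewis acid may consume the substrate before the C1–C2 bond forms, by protodesilylation of the tetrasubstituted allylsilane or by ionisation of the tertiary allylic silyl ether. The fallback gives up silicon control and uses a carbonyl-ene closure. It sets out from enol triflate 9: Fe(acac)3-catalysed cross-coupling with MeMgBr should give (4R)-4-[(tert-butyldimethylsilyl)oxy]-7,7-dimethoxy-2,3,4-trimethylhept-2-ene F1. Pyridinium tosylate in wet acetone then unmasks (4R)-4-[(tert-butyldimethylsilyl)oxy]-4,5,6-trimethylhept-5-enal F2. Me2AlCl in CH2Cl2 at −78 °C should then effect an intramolecular carbonyl-ene (Prins-type) cyclisation in which C1 bonds to C2 and a hydrogen is transferred from the C11 methyl group. Bonding through C11 instead would place two quaternary carbons side by side in a five-membered ring and is disfavoured. The fallback returns to the route at 13.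

Step 10. Hydrogen may be delivered to C11 from the wrong face, because the chair with an axial C5 silyloxy group can compete, which would lead to the cis-fused series. The fallback replaces substrate-controlled hydroboration by hydroxyl-directed hydrogenation. It sets out from 13:
- Dess–Martin oxidation gives (4R)-4-[(tert-butyldimethylsilyl)oxy]-2,2,4-trimethyl-3-methylidenecyclohexan-1-one F3, which removes the C2 hydroxyl that could direct to the opposite face.
- Bu4NF frees (4R)-4-hydroxy-2,2,4-trimethyl-3-methylidenecyclohexan-1-one F4.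
- Rhodium-catalysed dehydrogenative borylation (trans-RhCl(CO)(PPh3)2, B2pin2, toluene/MeCN, 80 °C) converts the 1,1-disubstituted alkene into (4R)-4-hydroxy-2,2,4-trimethyl-3-[(4,4,5,5-tetramethyl-1,3,2-dioxaborolan-2-yl)methylidene]cyclohexan-1-one F5, whose alkene geometry is irrelevant.
- Hydrogenation with [Ir(cod)(PCy3)(py)]PF6 and H2 in CH2Cl2 is directed by the tertiary allylic hydroxyl and should add hydrogen to C11 syn to O6, giving (3R,4R)-4-hydroxy-2,2,4-trimethyl-3-[(4,4,5,5-tetramethyl-1,3,2-dioxaborolan-2-yl)methyl]cyclohexan-1-one F6.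
- Suzuki–Miyaura coupling with vinyl bromide (PdCl2(dppf), Ag2O, K2CO3, THF, 70 °C) gives (3R,4R)-4-hydroxy-2,2,4-trimethyl-3-(prop-2-en-1-yl)cyclohexan-1-one F7.
- KN(SiMe3)2 (2.2 equiv) and PhNTf2 give (4R,5R)-4-hydroxy-4,6,6-trimethyl-5-(prop-2-en-1-yl)cyclohex-1-en-1-yl trifluoromethanesulfonate F8.
- Ni(cod)2/LiBr exchange then returns to the route at 20.

Step 19. The stabilised ylide may fail to add to the hindered, α-quaternary lactone carbonyl, and prolonged heating may open the epoxide. The fallback builds the dibromoalkene by carbanion addition and elimination instead of a Wittig reaction. It sets out from 25: LiCHBr2 (from CH2Br2 and LiN(i-Pr)2, THF, −90 °C) adds to the lactone carbonyl, and the lithium hemiketal is trapped cold with trifluoroacetic anhydride before the ring can open. This gives (3S,4S,5aR,7R,9aR)-7-bromo-2-(dibromomethyl)-3,4-epoxy-3,6,6,9a-tetramethyldecahydro-1-benzoxepin-2-yl trifluoroacetate F9 as a mixture of C2 epimers. DBU then eliminates trifluoroacetic acid across C7–C12, the only position with a removable hydrogen, and the fallback returns to the route at 26.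

Further compounds
F1 | step 9 | (4R)-4-[(tert-butyldimethylsilyl)oxy]-7,7-dimethoxy-2,3,4-trimethylhept-2-ene | CC(C)=C(C)[C@](C)(O[Si](C)(C)C(C)(C)C)CCC(OC)OC
F2 | step 9 | (4R)-4-[(tert-butyldimethylsilyl)oxy]-4,5,6-trimethylhept-5-enal | O=CCC[C@@](C)(O[Si](C)(C)C(C)(C)C)C(C)=C(C)C
F3 | step 10 | (4R)-4-[(tert-butyldimethylsilyl)oxy]-2,2,4-trimethyl-3-methylidenecyclohexan-1-one | CC1(C)C(=O)CC[C@@](C)(O[Si](C)(C)C(C)(C)C)C1=C
F4 | step 10 | (4R)-4-hydroxy-2,2,4-trimethyl-3-methylidenecyclohexan-1-one | CC1(C)C(=O)CC[C@@](C)(O)C1=C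
F5 | step 10 | (4R)-4-hydroxy-2,2,4-trimethyl-3-[(4,4,5,5-tetramethyl-1,3,2-dioxaborolan-2-yl)methylidene]cyclohexan-1-one | CC1(C)C(=O)CC[C@@](C)(O)C1=CB1OC(C)(C)C(C)(C)O1
F6 | step 10 | (3R,4R)-4-hydroxy-2,2,4-trimethyl-3-[(4,4,5,5-tetramethyl-1,3,2-dioxaborolan-2-yl)methyl]cyclohexan-1-one | CC1(C)C(=O)CC[C@@](C)(O)[C@@H]1CB1OC(C)(C)C(C)(C)O1
F7 | step 10 | (3R,4R)-4-hydroxy-2,2,4-trimethyl-3-(prop-2-en-1-yl)cyclohexan-1-one | CC1(C)C(=O)CC[C@@](C)(O)[C@@H]1CC=C
F8 | step 10 | (4R,5R)-4-hydroxy-4,6,6-trimethyl-5-(prop-2-en-1-yl)cyclohex-1-en-1-yl trifluoromethanesulfonate | CC1(C)C(OS(=O)(=O)C(F)(F)F)=CC[C@@](C)(O)[C@@H]1CC=C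
F9 | step 19 | (3S,4S,5aR,7R,9aR)-7-bromo-2-(dibromomethyl)-3,4-epoxy-3,6,6,9a-tetramethyldecahydro-1-benzoxepin-2-yl trifluoroacetate (C2 epimers) | CC1(C)[C@H](Br)CC[C@@]2(C)OC(OC(=O)C(F)(F)F)(C(Br)Br)[C@@]3(C)O[C@H]3C[C@H]12
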